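**Assumption:** the target has no stereocentre (it is achiral), so no stereocontrol is needed; 4,6-dibromoisatin is taken as a catalogue compound.

**Retrosynthetic overview**
1. The C2–Br bond comes from the lactam C=O of 4,6-dibromooxindole by deoxybromination with POBr3, which also aromatises the five-membered ring.
2. The oxindole CH2 comes from the C3 ketone of 4,6-dibromoisatin by Wolff–Kishner reduction.
3. No ring is formed in the route: the benzo-fused five-membered N-ring is bought intact in the isatin, with both aryl bromines already at C4 and C6.

**Route**

Step 1
Reactants: 1 4,6-dibromoisatin (4,6-dibromo-1H-indole-2,3-dione)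
Product: 3 4,6-dibromoindolin-2-one, via hydrazone 2 (not isolated)
Conditions: N2H4·H2O (neat, excess), 130 °C, 3–4 h; then ice/aq. HCl to pH 2, filter
Reagents that add atoms: none
Why: Wolff–Kishner reduction, in which only the ketone-like C3 carbonyl (not the amide C2) condenses with hydrazine to hydrazone 2, which loses N2 in the hot basic medium to leave CH2, with the aryl bromides untouched and no stereocentre created.

Step 2
Reactants: 3 4,6-dibromoindolin-2-one
Product: 5 2,4,6-tribromo-1H-indole, via dibromophosphate ester 4 (not isolated)
Conditions: POBr3 (2.5 equiv), imidazole (1.2 equiv), ClCH2CH2Cl, 80 °C; then ice-water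
Reagents that add atoms: phosphorus oxybromide (phosphoryl bromide), O=P(Br)(Br)Br
Why: Lactam deoxybromination (imidoyl-halide type activation), in which O-phosphorylation of the lactim gives 4, bromide displaces dibromophosphate at C2 by addition–elimination and tautomerisation gives the aromatic 2-bromoindole, with imidazole buffering HBr and the two ring bromines damping acid-triggered self-condensation at C3; no stereocentre is involved.

**Compound list**
1 | 4,6-dibromoisatin (4,6-dibromo-1H-indole-2,3-dione) | O=C1Nc2cc(Br)cc(Br)c2C1=O | starting material
2 | (3Z)-4,6-dibromo-3-hydrazinylideneindolin-2-one (isatin 3-hydrazone, not isolated) | N/N=C1\C(=O)Nc2cc(Br)cc(Br)c21 | intermediate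
3 | 4,6-dibromoindolin-2-one (4,6-dibromooxindole) | O=C1Cc2c(Br)cc(Br)cc2N1 | intermediate
4 | 4,6-dibromo-1H-indol-2-yl phosphorodibromidate (not isolated) | O=P(Br)(Br)Oc1cc2c(Br)cc(Br)cc2[nH]1 | intermediate
5 | 2,4,6-tribromo-1H-indole | Brc1cc(Br)c2cc(Br)[nH]c2c1 | target

**Totals**
Total step count: 2. Longest linear sequence: 2.

**Steps most likely to fail**
The route has only two steps, so both are ranked and there is no third.

Most at risk is step 2. The failure modes are incomplete conversion, condensation of the enolisable oxindole at C3 with the activated lactam, and acid-promoted decomposition of the 2-bromoindole on work-up. The fallback sets out from 3 and comes back at 5, and it changes the approach by blocking C3 with a removable carbon during the halogenation. Vilsmeier–Haack haloformylation of 3 (POBr3, DMF, CHCl3, reflux; aqueous NaHCO3 work-up) gives 2,4,6-tribromo-1H-indole-3-carbaldehyde F2, a stable vinylogous amide. Pinnick oxidation (NaClO2, NaH2PO4, 2-methyl-2-butene, t-BuOH/THF/H2O, rt) gives 2,4,6-tribromo-1H-indole-3-carboxylic acid F3. Protodecarboxylation of F3 (cat. K2CO3, DMF, about 110 °C), helped by the strain between the 2- and 4-bromines, then gives 5.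

Second is step 1. The failure modes are hydrazinolysis of the lactam, azine formation, or attack of hot hydrazine on the 4-bromide next to the ketone. The fallback sets out from 1 and comes back at 3, and it avoids hydrazine and strong base entirely. Selective reduction of the C3 ketone (NaBH4, MeOH/THF, 0 °C) gives racemic 4,6-dibromo-3-hydroxyindolin-2-one F1. Its benzylic α-hydroxy-amide C–O bond is then cleaved reductively (NaI, TMSCl, MeCN, rt to 60 °C; or H3PO2, cat. I2, AcOH, 80 °C) to give 3. The transient stereocentre of F1 is destroyed in this step, and the aryl bromides survive.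

**Further compounds**
F1 | step 1 | 4,6-dibromo-3-hydroxyindolin-2-one (racemic) | OC1C(=O)Nc2cc(Br)cc(Br)c21
F2 | step 2 | 2,4,6-tribromo-1H-indole-3-carbaldehyde | O=Cc1c(Br)[nH]c2cc(Br)cc(Br)c12
F3 | step 2 | 2,4,6-tribromo-1H-indole-3-carboxylic acid | OC(=O)c1c(Br)[nH]c2cc(Br)cc(Br)c12
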